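Readings and results were generated by integration with made-up constants; the scatter is artificial.

The south-east run had carried more capture agent than the flask I was planning, 1.50 of the substrate charge against 1.00, and I had to decide whether to charge the flask that way and leave it for 2.5 d.

the same everywhere: substrate 20 mM

| flask | solid reagent | capture agent | remark | time |
|---|---|---|---|---|
| south-east | 1.5 equiv | 30 mM | run made earlier |  |
| flask | 1.50 equiv | 20.0 mM |  | 2.5 d |

south-east run (percent of the substrate charged)

| time / h | double product / % | crystals / % |
|---|---|---|
| 2.50 | 0 | 0 |
| 5.00 | 2.3 | 0.1 |
| 8.00 | 7.4 | 0 |
| 10.0 | 9.6 | 1.5 |
| 12.0 | 13.6 | 4.7 |
| 15.0 | 18.0 | 9.2 |
| 20.0 | 25.2 | 15.8 |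

(readings scatter by 0.5 percentage points)

- amounts and yields of double product count crystals too
- given per volume of solution although it is solid: solid reagent, crystals
- the numbers in the tables scatter by 0.5 percentage points (one standard deviation)
- at the start none of the solid reagent is in solution
- coupling partner is what solid reagent becomes in solution
- no earlier run changes the charge of capture agent; that part of a forecast is a guess

- the double product and crystals together standing at 2.5 d, as a percentage of the substrate charged
- concentration of coupling partner in solution at 2.5 d, in percent of saturation

I began with the solid reagent. Each double product takes two couplings, so 75.0% of the substrate charged is the reagent ceiling: the equivalents of solid reagent charged divided by two, the share that could become double product if no coupling went elsewhere. Next I asked whether the time would do. Between 10.0 h and 20.0 h the south-east readings of double product rose by 0.0156 /h of the charge. At that pace, reckoned from the start and ignoring the lag in the readings, the ceiling lay 2.00 d away, less than the planned 2.5 d, so I left the time as it was. The open matter was capture agent: I supposed a fork, where a molecule that has coupled once either couples again or is lost to capture agent. No earlier run changes that charge, so my share at the fork was a guess, and I charged the flask as planned, expecting to fall short of the ceiling by an amount I could not read.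

The forecast gave 42% for double product and crystals together and 92% of saturation for coupling partner, holding that “the solution should approach saturation”.

The flask gave 45.2% of double product and crystals together, 60.3% of the reagent ceiling, with coupling partner at 0.353% of saturation and solid reagent, the limiting reagent, at 0% of its charge.

coupling partner + double product → tris adduct (k = 0.230 /M/min); coupling partner + single product → double product (k = 0.960 /M/min); crystals ⇌ double product, rate k3*(cs3 - [double product]) while solid is left; crystals form when [double product] > cs3 (solubility = 0.990 mM, k = 0.00550 /min); solid reagent ⇌ coupling partner, rate k4*(cs4 - [coupling partner]) while solid is left; crystals form when [coupling partner] > cs4 (solubility = 12.0 mM, k = 0.00190 /min); single product + capture agent → trapped intermediate (k = 0.0610 /M/min); substrate + coupling partner → single product (k = 0.370 /M/min) Single product, the substrate coupled once, went on to double product 2.0 times as fast as to trapped intermediate at 0.546 d, but 0.047 times as fast at 2.50 d, when trapped intermediate stood at 28.9%. The neighbour charged with capture agent at 4.00 of the substrate charge reached 32.5% of the same ceiling, 24.4%, with 59.1% as trapped intermediate.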